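**Retrosynthetic overview**
- The C14 ketone is unmasked last from a 1,3-dithiane; the C13–C14 bond comes from SN2 alkylation of lithiated 2-isobutyl-1,3-dithiane with an (E)-allylic bromide.
- The C13 bromide comes from the terminal (E)-allylic alcohol, made by SeO2 C–H oxidation of the (S)-furyl homofarnesyl acetate.
- Key step: the ester C–O bond and the C1 stereocentre are made together by acetylative dynamic kinetic resolution of the racemic furan-3-yl carbinol.
- The racemic carbinol comes from α-selective addition of farnesylbarium chloride to furan-3-carbaldehyde (C1–C2 bond); farnesyl chloride comes from (2E,6E)-farnesol.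
- Rings: the furan is bought; the only ring made is the temporary 1,3-dithiane (step 7), opened again in step 9.

Assumption: the antipode of the planar-chiral DMAP catalyst that acetylates the (S)-carbinol faster is fixed by a small test resolution on racemic 6, and that antipode is used in step 4.

**Route**

Step 1
Reactants: 1 (2E,6E)-farnesol
Product: 3 (2E,6E)-farnesyl chloride, via farnesyl mesylate 2 (not isolated)
Conditions: MsCl, LiCl, 2,4,6-collidine, DMF, 0 °C
Reagents that add atoms: lithium chloride, [Li+].[Cl-]
Why: Mesylation followed by SN2 displacement with chloride (Collington–Meyers allylic chlorination) converts the primary allylic alcohol at 0 °C without allylic shift or E/Z loss.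

Step 2
Reactants: 3 (2E,6E)-farnesyl chloride; 4 furan-3-carbaldehyde
Product: 6 rac-(3E,7E)-1-(furan-3-yl)-4,8,12-trimethyltrideca-3,7,11-trien-1-ol, via farnesylbarium chloride 5 (not isolated)
Conditions: Ba* (from BaI2 + 2 lithium biphenylide, THF, rt); 3, THF, −78 °C; then 4, −78 °C; aq. NH4Cl
Reagents that add atoms: none
Why: Allylbarium reagents made at −78 °C keep their alkene geometry and add to aldehydes at the α-carbon (α-selective allylmetal carbonyl addition, Barbier–Grignard type), giving the linear homoallylic alcohol with both E alkenes intact; C1 is formed racemic.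

Step 3
Reactants: 7 acetic acid
Product: 8 acetyl isopropyl carbonate
Conditions: i-PrOCOCl, Et3N, Et2O, 0 °C; filter, concentrate, use cold
Reagents that add atoms: isopropyl chloroformate, CC(C)OC(Cl)=O
Why: Acylation of the carboxylate by a chloroformate (mixed carboxylic–carbonic anhydride formation) gives an acetyl donor whose leaving fragments are neutral.

Step 4
Reactants: 6 rac-(3E,7E)-1-(furan-3-yl)-4,8,12-trimethyltrideca-3,7,11-trien-1-ol; 8 acetyl isopropyl carbonate
Product: 9 (1S,3E,7E)-1-(furan-3-yl)-4,8,12-trimethyltrideca-3,7,11-trien-1-yl acetate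
Conditions: (η5-C5Ph5)Ru(CO)2Cl (5 mol %), KOt-Bu (5 mol %), planar-chiral (η5-C5Ph5)Fe(η5-C10H11N2) [4-(dimethylamino)pyrindinyl iron complex, (S)-selective antipode, 2 mol %], 8 (1.5 equiv), t-amyl alcohol/toluene 1:1, 10 °C
Reagents that add atoms: none
Why: Proposed new method: acetylative dynamic kinetic resolution of a furan-3-yl homoallylic carbinol. The ruthenium alkoxide of 6 undergoes reversible β-hydride elimination and re-insertion through a ketone–hydride pair that stays on the metal, so the two enantiomers of 6 interconvert. The N-acetylpyridinium ion formed from the chiral DMAP complex and 8 (which leaves only CO2 and isopropanol, so no acid poisons the ruthenium) transfers acetyl faster to the (S)-carbinol by telling the flat furan-3-yl group from the CH2 chain. This forms the ester C–O bond and sets C1 as S in one operation, and the trisubstituted alkenes are inert to both catalysts. The closest known reaction type is the non-enzymatic ruthenium/chiral-DMAP dynamic kinetic resolution of simple 1-arylalkanols (and the lipase/ruthenium variant), which has not been shown on a furan-3-yl carbinol carrying a skipped polyene chain. By that analogy about 90% ee or better is expected, to be checked by chiral HPLC.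

Step 5
Reactants: 9 (1S,3E,7E)-1-(furan-3-yl)-4,8,12-trimethyltrideca-3,7,11-trien-1-yl acetate
Product: 10 (1S,3E,7E,11E)-1-(furan-3-yl)-13-hydroxy-4,8,12-trimethyltrideca-3,7,11-trien-1-yl acetate
Conditions: SeO2 (0.3 equiv), t-BuOOH (3 equiv), salicylic acid (0.1 equiv), CH2Cl2, 0 °C to rt; stop at partial conversion, recycle 9
Reagents that add atoms: tert-butyl hydroperoxide, CC(C)(C)OO (terminal source of the new oxygen, passed on through selenium dioxide, O=[Se]=O)
Why: The SeO2 ene reaction followed by [2,3]-sigmatropic shift (catalytic SeO2/t-BuOOH allylic oxidation) goes for the E-methyl group of the terminal, least hindered trisubstituted alkene, as it does in farnesyl esters; the near-neutral conditions leave the furan, the ester and C1 alone.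

Step 6
Reactants: 10 (1S,3E,7E,11E)-1-(furan-3-yl)-13-hydroxy-4,8,12-trimethyltrideca-3,7,11-trien-1-yl acetate
Product: 11 (1S,3E,7E,11E)-13-bromo-1-(furan-3-yl)-4,8,12-trimethyltrideca-3,7,11-trien-1-yl acetate
Conditions: PPh3, CBr4, CH2Cl2, 0 °C; use at once
Reagents that add atoms: carbon tetrabromide, BrC(Br)(Br)Br
Why: Appel reaction: bromide displaces the alkoxyphosphonium group in an SN2 step at the primary allylic carbon, without allylic shift or loss of the E geometry.

Step 7
Reactants: 12 3-methylbutanal
Product: 13 2-(2-methylpropyl)-1,3-dithiane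
Conditions: HS(CH2)3SH, BF3·OEt2 (cat.), CH2Cl2, 0 °C to rt
Reagents that add atoms: propane-1,3-dithiol, SCCCS
Why: Lewis-acid-catalysed thioacetalisation of an aldehyde, the first half of the Corey–Seebach umpolung.

Step 8
Reactants: 13 2-(2-methylpropyl)-1,3-dithiane; 11 (1S,3E,7E,11E)-13-bromo-1-(furan-3-yl)-4,8,12-trimethyltrideca-3,7,11-trien-1-yl acetate
Product: 15 (1S,3E,7E,11E)-1-(furan-3-yl)-4,8,12-trimethyl-13-[2-(2-methylpropyl)-1,3-dithian-2-yl]trideca-3,7,11-trien-1-yl acetate, via 2-lithio-2-isobutyl-1,3-dithiane 14 (not isolated)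
Conditions: 13 (1.15 equiv), n-BuLi (1.1 equiv), THF, −30 °C, 2 h; then 11 (1.0 equiv), −78 °C, 30 min; AcOH quench at −78 °C
Reagents that add atoms: none
Why: Corey–Seebach alkylation: the tertiary dithianyl anion attacks the primary allylic bromide in an SN2 step within minutes at −78 °C, which should be faster than its addition to the secondary acetate, and the E alkene is kept.

Step 9
Reactants: 15 (1S,3E,7E,11E)-1-(furan-3-yl)-4,8,12-trimethyl-13-[2-(2-methylpropyl)-1,3-dithian-2-yl]trideca-3,7,11-trien-1-yl acetate
Product: 16 (1S,3E,7E,11E)-1-(furan-3-yl)-4,8,12,16-tetramethyl-14-oxoheptadeca-3,7,11-trien-1-yl acetate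
Conditions: MeI (excess), CaCO3, MeCN/H2O 4:1, 40 °C, dark
Reagents that add atoms: water, O
Why: Alkylative thioacetal hydrolysis (S-methylation, then attack of water) under CaCO3 buffer unmasks the ketone without acid or base, so the β,γ-alkene stays out of conjugation and the ester and stereocentre at C1 are untouched.

**Compound list**
1 | (2E,6E)-farnesol [(2E,6E)-3,7,11-trimethyldodeca-2,6,10-trien-1-ol] | OC/C=C(\C)CC/C=C(\C)CCC=C(C)C | starting material
2 | (2E,6E)-farnesyl methanesulfonate | CS(=O)(=O)OC/C=C(\C)CC/C=C(\C)CCC=C(C)C | intermediate (not isolated)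
3 | (2E,6E)-farnesyl chloride | ClC/C=C(\C)CC/C=C(\C)CCC=C(C)C | intermediate
4 | furan-3-carbaldehyde | O=Cc1ccoc1 | starting material
5 | (2E,6E)-farnesylbarium chloride | Cl[Ba]C/C=C(\C)CC/C=C(\C)CCC=C(C)C | intermediate (not isolated)
6 | rac-(3E,7E)-1-(furan-3-yl)-4,8,12-trimethyltrideca-3,7,11-trien-1-ol | OC(C/C=C(\C)CC/C=C(\C)CCC=C(C)C)c1ccoc1 | intermediate
7 | acetic acid | CC(=O)O | starting material
8 | acetyl isopropyl carbonate (acetic isopropyl carbonic anhydride) | CC(=O)OC(=O)OC(C)C | intermediate
9 | (1S,3E,7E)-1-(furan-3-yl)-4,8,12-trimethyltrideca-3,7,11-trien-1-yl acetate | CC(=O)O[C@@H](C/C=C(\C)CC/C=C(\C)CCC=C(C)C)c1ccoc1 | intermediate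
10 | (1S,3E,7E,11E)-1-(furan-3-yl)-13-hydroxy-4,8,12-trimethyltrideca-3,7,11-trien-1-yl acetate | CC(=O)O[C@@H](C/C=C(\C)CC/C=C(\C)CC/C=C(\C)CO)c1ccoc1 | intermediate
11 | (1S,3E,7E,11E)-13-bromo-1-(furan-3-yl)-4,8,12-trimethyltrideca-3,7,11-trien-1-yl acetate | CC(=O)O[C@@H](C/C=C(\C)CC/C=C(\C)CC/C=C(\C)CBr)c1ccoc1 | intermediate
12 | 3-methylbutanal (isovaleraldehyde) | CC(C)CC=O | starting material
13 | 2-(2-methylpropyl)-1,3-dithiane | CC(C)CC1SCCCS1 | intermediate
14 | 2-lithio-2-(2-methylpropyl)-1,3-dithiane | [Li]C1(CC(C)C)SCCCS1 | intermediate (not isolated)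
15 | (1S,3E,7E,11E)-1-(furan-3-yl)-4,8,12-trimethyl-13-[2-(2-methylpropyl)-1,3-dithian-2-yl]trideca-3,7,11-trien-1-yl acetate | CC(=O)O[C@@H](C/C=C(\C)CC/C=C(\C)CC/C=C(\C)CC1(CC(C)C)SCCCS1)c1ccoc1 | intermediate
16 | (1S,3E,7E,11E)-1-(furan-3-yl)-4,8,12,16-tetramethyl-14-oxoheptadeca-3,7,11-trien-1-yl acetate | CC(=O)O[C@@H](C/C=C(\C)CC/C=C(\C)CC/C=C(\C)CC(=O)CC(C)C)c1ccoc1 | target

**Step count**
Total step count: 9 (steps 3 and 7 are one-operation reagent preparations).
Longest linear sequence: 7 (steps 1, 2, 4, 5, 6, 8, 9, from farnesol).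

**Three steps most likely to fail**

Step 4 (the proposed new step). The risks are slow racemisation, release and conjugation of the β,γ-unsaturated furyl ketone from the ruthenium, and a selectivity too low for a single enantiomer. The fallback uses known chemistry, sets out from 6 and comes back at 9. Oxidise 6 with activated MnO2 (CH2Cl2, rt) to the ketone (3E,7E)-1-(furan-3-yl)-4,8,12-trimethyltrideca-3,7,11-trien-1-one F1. Reduce it with BH3·SMe2 and (R)-2-methyl-CBS-oxazaborolidine (toluene, −20 °C; Corey–Bakshi–Shibata reduction with furan-3-yl as the large group) to the alcohol (1S,3E,7E)-1-(furan-3-yl)-4,8,12-trimethyltrideca-3,7,11-trien-1-ol F2. Acetylate with Ac2O, pyridine and catalytic DMAP to reach 9.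

Step 5. The risks are oxidation at the two inner alkenes, over-oxidation to the enal, and attack of the peroxide on the furan, on late and enantio-enriched material. The fallback sets out from 9 and comes back at 10. Cross-metathesis of the terminal isopropylidene group of 9 with excess methacrolein (second-generation Hoveyda–Grubbs catalyst, RuCl2(H2IMes)(=CH-C6H4-2-O-i-Pr) with H2IMes = 1,3-dimesitylimidazolidin-2-ylidene, CH2Cl2, 40 °C) gives the E-enal (1S,3E,7E,11E)-1-(furan-3-yl)-4,8,12-trimethyl-13-oxotrideca-3,7,11-trien-1-yl acetate F3. Luche reduction (NaBH4, CeCl3·7H2O, MeOH, −20 °C) then gives 10.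

Step 8. The risk is that the dithianyl anion deprotonates or adds to the C1 acetate instead of alkylating cleanly. The fallback sets out from 11 and comes back at 15, and changes the protecting logic: the acetate is given up as a sacrificial group and the ester is rebuilt afterwards. Add 11 to 2.2 equiv of 14 at −78 °C and warm to −20 °C, so that the excess carbanion also takes off the acetyl group. This gives the alcohol (1S,3E,7E,11E)-1-(furan-3-yl)-4,8,12-trimethyl-13-[2-(2-methylpropyl)-1,3-dithian-2-yl]trideca-3,7,11-trien-1-ol F4; the C1–O bond is never broken, so the configuration is kept. Re-form the ester with Ac2O, pyridine and catalytic DMAP to reach 15.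

Further compounds
F1 | step 4 | (3E,7E)-1-(furan-3-yl)-4,8,12-trimethyltrideca-3,7,11-trien-1-one | O=C(C/C=C(\C)CC/C=C(\C)CCC=C(C)C)c1ccoc1
F2 | step 4 | (1S,3E,7E)-1-(furan-3-yl)-4,8,12-trimethyltrideca-3,7,11-trien-1-ol | O[C@@H](C/C=C(\C)CC/C=C(\C)CCC=C(C)C)c1ccoc1
F3 | step 5 | (1S,3E,7E,11E)-1-(furan-3-yl)-4,8,12-trimethyl-13-oxotrideca-3,7,11-trien-1-yl acetate | CC(=O)O[C@@H](C/C=C(\C)CC/C=C(\C)CC/C=C(\C)C=O)c1ccoc1
F4 | step 8 | (1S,3E,7E,11E)-1-(furan-3-yl)-4,8,12-trimethyl-13-[2-(2-methylpropyl)-1,3-dithian-2-yl]trideca-3,7,11-trien-1-ol | O[C@@H](C/C=C(\C)CC/C=C(\C)CC/C=C(\C)CC1(CC(C)C)SCCCS1)c1ccoc1
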